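The ratio I wanted was left-handed product to right-handed product, read across the earlier runs.

| setting | Friday's | Monday's | Tuesday's | elm | larch |
|---|---|---|---|---|---|
| left-handed substrate | 0.013 M | 0.013 M | 0.013 M | 0.013 M | 0.013 M |
| right-handed substrate | 0.013 M | 0.013 M | 0.013 M | 0.013 M | 0.013 M |
| coupling partner | 0.014 M | 0.016 M | 0.020 M | 0.0260 M | 0.0120 M |
| racemization catalyst | 0.65 mM | 0.65 mM | 0.65 mM | 0.65 mM | 0.65 mM |
| impurity | 0.15 mM | 0.15 mM | 0.15 mM | 0.15 mM | 0.15 mM |
| remark | run made earlier | run made earlier | run made earlier |  |  |
| time |  |  |  | 2.5 min | 2.5 min |

- Friday's (time / min: left-handed product / %, right-handed product / %): 0.200: 2, 2; 0.667: 6, 4; 1.33: 18, 6; 2.00: 21, 10; 2.50: 21, 11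
- Monday's (time / min: left-handed product / %, right-handed product / %): 0.200: 4, 0; 0.667: 8, 2; 1.33: 18, 10; 2.00: 21, 4; 2.50: 25, 9
- Tuesday's (time / min: left-handed product / %, right-handed product / %): 0.200: 8, 4; 0.667: 15, 2; 1.33: 25, 8; 2.00: 28, 11; 2.50: 30, 8

(scatter of a reading: 2 percentage points)

- coupling partner is single-handed; left-handed substrate and right-handed substrate are mirror images of each other, charged as a racemate, each of them at the stated concentration
- an excess is the difference of the two amounts in percent of their sum
- an excess is below zero if the other one leads
- the handed part of coupling partner does not stay in what it makes, so the products of the two hands are mirror images too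

* the flask that ends with the higher excess of left-handed product over right-handed product in the product, or "neither" when 2 percentage points or less lies between them (elm / larch / neither)
* excess of left-handed product over right-handed product in the product at the end, elm
* excess of left-handed product over right-handed product in the product at the end, larch

I kept a ledger of the coupling partner. Each mole used enters one of two columns, left-handed product or right-handed product. Both columns draw on the same partner, so I took its amount to cancel from the ratio of their rates. Summed over Friday's, Monday's and Tuesday's readings, the columns stood at 250% and 91.0%. That is a selectivity factor, as read, of 2.75. It gave 73.3% for the left share, the part of each mole of used partner that enters left-handed product. The excess is then the left share less the rest: 46.6%.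

The first two sampling times gave 50.9%, and the last two gave 46.7%. I saw no clear drift.

Elm charged partner at 1.00 of the two substrates together. Larch charged 0.462, so partner is the limiting reagent there. Once its partner is used up, larch's books close at 33.8% left-handed product and 12.3% right-handed product. My reckoning gave both flasks 46.6%, hence neither.

The forecast differed: elm 62%, larch 26%, so elm. It read the excess as rising with partner, about 33%, 46% and 57% for Friday's, Monday's and Tuesday's, and it said: “This dependence is empirical and its mechanism is unexplained”. Friday's last excess carried a scatter of about 9.3 percentage points, so I kept my flat share.

The flasks gave 49.0% for elm and 49.6% for larch, so the answer was neither.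

    coupling partner + left-handed substrate → left-handed product (k = 0.390 M⁻¹ s⁻¹)
    coupling partner + right-handed substrate → right-handed product (k = 0.130 M⁻¹ s⁻¹)
    left-handed substrate + racemization catalyst ⇌ right-handed substrate + racemization catalyst, rate k3*[racemization catalyst]*[left-handed substrate] forward; the back reaction follows from the equilibrium constant (k = 180 M⁻¹ s⁻¹)
    racemization catalyst + impurity → spent catalyst (k = 37000 M⁻¹ s⁻¹)

At 25.0 min larch had 0.230% of its partner left and held 34.5% left-handed product against the 33.8% of my ledger, with left-handed substrate at 27.0% and right-handed substrate at 27.0%. A larch with partner raised to 1.85 of the two substrates held 74.4% of the charge as product at 2.50 min. The left share of that is 54.6%, and that flask held 55.1% left-handed product.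

The readings were computed with constants of no real substance; the scatter is artificial.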